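In a closed flask the charge of starting material is conserved, so whatever has not become product is either still there or has gone elsewhere, and that is how we would read your two runs before giving you a quick number.

| setting | east | south-east | noon | summer |
|---|---|---|---|---|
| starting material | 0.80 M | 0.80 M | 0.80 M | 0.80 M |
| free catalyst | 74 mM | 160 mM | 110 mM | 110 mM |
| temperature | 55 °C | 80 °C | 60 °C | 100 °C |
| remark | run made earlier | run made earlier |  |  |
| time |  |  | 20 min | 20 min |

| run | time / min | product / % |
|---|---|---|
| east | 10.0 | 1.8 |
| east | 15.0 | 3.2 |
| east | 25.0 | 7.3 |
| east | 40.0 | 12.1 |
| east | 80.0 | 22.6 |
| east | 120 | 28.7 |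
| south-east | 5.00 | 31.7 |
| south-east | 10.0 | 49.1 |
| south-east | 15.0 | 56.9 |
| south-east | 20.0 | 59.4 |
| south-east | 25.0 | 61.3 |
| south-east | 30.0 | 62.3 |

(standard deviation of a reading: 0.5 percentage points)

- the flask that ends with the higher amount of product, in percent of the starting material charged, or "neither" when 2 percentage points or less lies between them (noon / summer / neither)
- final product, as a percentage of the starting material charged, in noon
- final product, as a percentage of the starting material charged, in summer



The south-east run goes from 61.3% to 62.3% over its last readings, and we read that levelling as a race between product and a loss we cannot see, close to its end. At a fixed charge of starting material, the odds of such a race should grow with the free catalyst. The last reading of the south-east run therefore gives a race number of 8.26, meaning the odds of product against the rest of the charge, divided by the charged free catalyst as a fraction of the charged starting material; it is a kind of selectivity factor. Both new flasks charge free catalyst at a fraction of 13.7% of the starting material, so, assuming the race number holds across temperature, we estimate their plateau at 53.2%. We expect summer, hotter than the south-east run, to come close to that plateau by 20 min. The east run, cooler than noon and with less free catalyst, had 7.3% at 25.0 min; we expect noon to stand well below that plateau at 20 min, and we have no better figure for noon than your forecast's.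

That forecast says summer, with 16% for noon and 70% for summer, leaning to an equilibrium because “the clean exponential and the temperature-driven plateau lean slightly towards equilibrium”. We agree on the flask and differ on summer, with 53.2% against 70%.

The flasks give 14.1% in noon and 55.1% in summer, so summer ends higher.

    starting material + free catalyst → catalyst intermediate A (k = 0.0970 L mol⁻¹ s⁻¹, Ea = 79.0 kJ mol⁻¹)
    2 starting material → homo dimer (k = 0.00640 L mol⁻¹ s⁻¹, Ea = 73.0 kJ mol⁻¹)
    catalyst intermediate A ⇌ catalyst intermediate B (K = 2.30, k = 0.690 s⁻¹, Ea = 86.0 kJ mol⁻¹, ΔH = 6.00 kJ mol⁻¹)
    product + catalyst intermediate B → spent catalyst (k = 0.00110 L mol⁻¹ s⁻¹, Ea = 92.0 kJ mol⁻¹)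
    catalyst intermediate B ⇌ free catalyst + product (K = 1.50 M, k = 0.150 s⁻¹, Ea = 101 kJ mol⁻¹, ΔH = −45.0 kJ mol⁻¹)
    (constants at 100 °C)

Summer stops short of the charge because starting material pairs off into homo dimer: with that step taken away, summer gives 89.7% rather than 55.1%. Read back from its own product, summer has a race number of 8.92, against our 8.26. Noon left to 200 min, with 0.329% of its starting material remaining, holds 51.7% product, a race number of 7.79.

(The runs are calculated on assumed constants; noise was put on by code.)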